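The numbering is O1, C2H2, C3(CH3)=C4H, C5H2, C5a, C6(OH), C7(acyl), C8(OH), C9H, C9a. The target has no stereocentre, and the seven-membered ring holds the C3=C4 bond cis.
Retrosynthetic cuts: first C7–C(=O), which separates an aryl anion from the amide of dihydrocaffeic acid. Then C3–C4 and C4–C5 are cut together, which lifts the single carbon C4 out of the oxepine.
Enabling feature: C4 is a lone CH between methyl-bearing C3 and benzylic C5. Without it, O1–C2–C3–C5–C5a–C9a is the pyran ring of a 3-methyl-2H-chromene, and the oxygens at C6, C8 and C9a can carry the C5 cation that ring enlargement creates.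
Forward, first half: flopropione supplies the arene and formaldehyde closes the pyranone (C2–C3, then O1–C2). Reduction, bromination of the C–H between the two MOM ethers and dehydration then give the chromene.
Forward, second half: bromoform delivers C4 as CBr2, and a silver salt with a silane enlarges the pyran to the oxepine. The aryl bromide is exchanged for lithium and joined to the side chain, the leftover C4 bromide is exchanged and protonated in the same flask, and acid frees the four phenols.

Key step: step 6

Remark: every sp3 stereocentre met on the way (chromanone, chromanols, mesylate, cyclopropane, C5 ester, hemiaminals) is racemic or a diastereomer mixture and is gone in the target, so the SMILES carry no stereo descriptors. Paraformaldehyde is written as its monomer.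

Step 1
Reactants: 1 flopropione [1-(2,4,6-trihydroxyphenyl)propan-1-one]
Product: 2 1-[2-hydroxy-4,6-bis(methoxymethoxy)phenyl]propan-1-one
Conditions: MOMCl (2.2 equiv), i-Pr2NEt, CH2Cl2, 0 °C → rt
Reagents that add atoms: chloromethyl methyl ether, COCCl
Why: In this phenol O-alkylation the hydroxyl hydrogen-bonded to the ketone is the least nucleophilic and stays free, which is the usual outcome for acylphloroglucinols.

Step 2
Reactants: 2 1-[2-hydroxy-4,6-bis(methoxymethoxy)phenyl]propan-1-one; 3 paraformaldehyde
Product: 5 (±)-5,7-bis(methoxymethoxy)-3-methylchroman-4-one, via alpha-methylene ketone 4 (not isolated)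
Conditions: (CH2O)n, Et2NH, EtOH, reflux
Reagents that add atoms: formaldehyde (from paraformaldehyde 3), C=O
Why: Mannich condensation at the ketone alpha-CH2, loss of the amine and 6-endo-trig oxa-Michael closure by the free phenol form the standard route from 2'-hydroxyaryl alkyl ketones to 3-substituted chroman-4-ones, and the racemic C3 centre is erased in step 5.

Step 3
Reactants: 5 (±)-5,7-bis(methoxymethoxy)-3-methylchroman-4-one
Product: 6 5,7-bis(methoxymethoxy)-3-methylchroman-4-ol (racemic cis/trans mixture)
Conditions: NaBH4, MeOH–THF, 0 °C → rt; aq NaHCO3 work-up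
Reagents that add atoms: none
Why: Borohydride 1,2-reduction of the aryl ketone leaves the MOM acetals untouched, the diastereomer mixture is irrelevant because both centres disappear, and the basic work-up protects the easily ionised benzylic alcohol.

Step 4
Reactants: 6 5,7-bis(methoxymethoxy)-3-methylchroman-4-ol
Product: 8 6-bromo-5,7-bis(methoxymethoxy)-3-methylchroman-4-ol, via dilithio species 7 (not isolated)
Conditions: n-BuLi (2.3 equiv), THF, 0 °C; BrCH2CH2Br, −78 °C → rt; H2O
Reagents that add atoms: 1,2-dibromoethane, BrCCBr
Why: In this directed ortho-metalation the second equivalent of base, after O–H deprotonation, should take C6–H, the only ring hydrogen flanked by two chelating MOM ethers (C8–H has one MOM ether and the ring oxygen); the saturated chromanol offers no allylic C–H, and the aryllithium takes bromine from dibromoethane with loss of ethene.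

Step 5
Reactants: 8 6-bromo-5,7-bis(methoxymethoxy)-3-methylchroman-4-ol
Product: 10 6-bromo-5,7-bis(methoxymethoxy)-3-methyl-2H-chromene, via C4 mesylate 9 (not isolated)
Conditions: MsCl, Et3N (excess), CH2Cl2, 0 °C → rt
Reagents that add atoms: none
Why: The mesylate of so electron-rich a benzylic alcohol ionises as it forms and loses its only beta-hydrogen (C3–H), the usual E1-type dehydration of chroman-4-ols to 2H-chromenes, and the amine buffer spares the MOM acetals and the acid-sensitive styrene.

Step 6
Reactants: 10 6-bromo-5,7-bis(methoxymethoxy)-3-methyl-2H-chromene; 11 bromoform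
Product: 15 4,7-dibromo-6,8-bis(methoxymethoxy)-3-methyl-2,5-dihydro-1-benzoxepine, via dibromocyclopropane 12 (not isolated), via bromoallyl cation 13 (not isolated), via C5 trifluoroacetate 14 (not isolated)
Conditions: CHBr3 (2.5 equiv), KOt-Bu (3 equiv), toluene–hexane, −20 → 0 °C; Celite filtration under Ar, volatiles off at ≤ 20 °C; crude 12, Et3SiH (5 equiv), CH2Cl2, −40 °C, then AgOCOCF3 (1.2 equiv in Et2O, dropwise, dark), −40 → 0 °C; aq NaHCO3
Reagents that add atoms: bromoform (11), BrC(Br)Br
Why: Proposed new method: KOt-Bu turns 11 into dibromocarbene, which adds in a concerted suprafacial cheletropic step to the electron-rich, trisubstituted, styrene-type C3=C4 bond of 10 and thereby makes both new skeletal bonds (C3–C4 and C4–C5 in oxepine numbering) in the cis-fused cyclopropane 12. Silver ion then removes the endo bromide (syn to the pyran ring) while the shared ring-fusion bond opens by disrotation, the two-electron electrocyclic mode that the Woodward–Hoffmann–DePuy rule couples to a cis allyl cation, so the oxepine is closed by enlargement of the fused six-three bicycle and not by cyclisation of a chain. Cation 13 is long-lived because O1, O6 and O8 stand ortho and para to C5a, collapse with trifluoroacetate to ester 14 is reversible, and hydride transfer from Et3SiH is the only irreversible exit; its by-product Et3SiOCOCF3 leaves the MOM acetals alone, whereas a tetrafluoroborate salt would end as BF3, which together with silane strips such acetals. The closest known reaction types are the silver-assisted ring enlargement of dihalocarbene adducts of cyclic alkenes with capture by solvent or counter-ion and the ionic hydrogenation of benzylic cations with silanes, and only their merger is untested. The step needs hydride at C5 instead of C3 and hydride transfer faster than proton loss: the first should follow from the charge being drawn to the secondary benzylic terminus by the trioxygenated arene, from the full substitution of C3 and from the tetrasubstituted bromoalkene that forms, the second from a fivefold excess of silane already present when the silver salt is dripped in cold, an order of addition that also lets the cyclopropane consume the silver before it can oxidise the silane. No stereocentre is carried on, since the two of racemic 12 are erased on opening and the ring fixes the C3=C4 geometry.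

Step 7
Reactants: 16 3-(3,4-dihydroxyphenyl)propanoic acid
Product: 17 methoxymethyl 3-[3,4-bis(methoxymethoxy)phenyl]propanoate
Conditions: MOMCl (3.5 equiv), i-Pr2NEt, CH2Cl2, 0 °C → rt
Reagents that add atoms: chloromethyl methyl ether, COCCl
Why: Exhaustive O-alkylation caps both catechol hydroxyls and the carboxylate in one operation, and the resulting MOM ester serves as the acyl donor of the next step.

Step 8
Reactants: 17 methoxymethyl 3-[3,4-bis(methoxymethoxy)phenyl]propanoate
Product: 18 3-[3,4-bis(methoxymethoxy)phenyl]-N-methoxy-N-methylpropanamide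
Conditions: MeNH(OMe)·HCl, i-PrMgCl, THF, −20 → 0 °C
Reagents that add atoms: N,O-dimethylhydroxylamine hydrochloride, CNOC.Cl
Why: Aminolysis of an ester by the chloromagnesium amide made in the flask is the standard ester-to-Weinreb-amide conversion, and aryl MOM ethers are inert to it.

Step 9
Reactants: 15 4,7-dibromo-6,8-bis(methoxymethoxy)-3-methyl-2,5-dihydro-1-benzoxepine; 18 3-[3,4-bis(methoxymethoxy)phenyl]-N-methoxy-N-methylpropanamide
Product: 22 1-[6,8-bis(methoxymethoxy)-3-methyl-2,5-dihydro-1-benzoxepin-7-yl]-3-[3,4-bis(methoxymethoxy)phenyl]propan-1-one, via aryllithium 19 (not isolated), via bromo hemiaminal alkoxide 20 (not isolated), via alkenyllithium 21 (not isolated)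
Conditions: n-BuLi (1.05 equiv), THF, −78 °C; 18 (1.0 equiv), −78 → −20 °C; t-BuLi (3.5 equiv), −78 °C; MeOH, −78 °C; aq NH4Cl
Reagents that add atoms: none
Why: Bromine–lithium exchange is combined with the Weinreb ketone synthesis: the reversible exchange with n-BuLi should settle on C7, where two flanking MOM oxygens hold the lithium, the aryllithium adds once to 18, the chelated tetrahedral adduct masks the ketone while t-BuLi exchanges the remaining alkenyl bromide, methanol protonates C4, and at −78 °C exchange outruns deprotonation of the base-sensitive C2 and C5 methylenes.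

Step 10
Reactants: 22 1-[6,8-bis(methoxymethoxy)-3-methyl-2,5-dihydro-1-benzoxepin-7-yl]-3-[3,4-bis(methoxymethoxy)phenyl]propan-1-one
Product: 23 target CNP0203471.0, 3-(3,4-dihydroxyphenyl)-1-(6,8-dihydroxy-3-methyl-2,5-dihydro-1-benzoxepin-7-yl)propan-1-one
Conditions: HCl (3 M aq), MeOH, 45 °C
Reagents that add atoms: none
Why: Acid-catalysed acetal exchange removes all four MOM groups as it routinely does on prenylated polyphenols, and the ring alkene should be less prone to protonation than a prenyl group because its tertiary cation would sit beta to O1.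

Compound list
1 | flopropione, 1-(2,4,6-trihydroxyphenyl)propan-1-one | CCC(=O)c1c(O)cc(O)cc1O | starting material
2 | 1-[2-hydroxy-4,6-bis(methoxymethoxy)phenyl]propan-1-one | CCC(=O)c1c(O)cc(OCOC)cc1OCOC | intermediate
3 | paraformaldehyde (reacts as formaldehyde) | C=O | starting material
4 | 1-[2-hydroxy-4,6-bis(methoxymethoxy)phenyl]-2-methylprop-2-en-1-one (not isolated) | C=C(C)C(=O)c1c(O)cc(OCOC)cc1OCOC | intermediate
5 | (±)-5,7-bis(methoxymethoxy)-3-methylchroman-4-one | CC1COc2cc(OCOC)cc(OCOC)c2C1=O | intermediate
6 | 5,7-bis(methoxymethoxy)-3-methylchroman-4-ol, racemic cis/trans mixture | CC1COc2cc(OCOC)cc(OCOC)c2C1O | intermediate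
7 | lithium 6-lithio-5,7-bis(methoxymethoxy)-3-methylchroman-4-olate (not isolated) | CC1COc2cc(OCOC)c([Li])c(OCOC)c2C1O[Li] | intermediate
8 | 6-bromo-5,7-bis(methoxymethoxy)-3-methylchroman-4-ol, racemic cis/trans mixture | CC1COc2cc(OCOC)c(Br)c(OCOC)c2C1O | intermediate
9 | 6-bromo-5,7-bis(methoxymethoxy)-3-methylchroman-4-yl methanesulfonate (not isolated) | CC1COc2cc(OCOC)c(Br)c(OCOC)c2C1OS(C)(=O)=O | intermediate
10 | 6-bromo-5,7-bis(methoxymethoxy)-3-methyl-2H-chromene | CC1=Cc2c(OCOC)c(Br)c(OCOC)cc2OC1 | intermediate
11 | bromoform | BrC(Br)Br | starting material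
12 | 1,1,6-tribromo-5,7-bis(methoxymethoxy)-1a-methyl-1,1a,2,7b-tetrahydrocyclopropa[c]chromene, racemic, cis-fused (not isolated) | CC12COc3cc(OCOC)c(Br)c(OCOC)c3C1C2(Br)Br | intermediate
13 | 4,7-dibromo-6,8-bis(methoxymethoxy)-3-methyl-2H-1-benzoxepin-5-ylium, the 2-bromoallyl cation over C3–C4–C5 (not isolated) | CC1=C(Br)[CH+]c2c(cc(OCOC)c(Br)c2OCOC)OC1 | intermediate
14 | 4,7-dibromo-6,8-bis(methoxymethoxy)-3-methyl-2,5-dihydro-1-benzoxepin-5-yl trifluoroacetate, racemic (not isolated) | CC1=C(Br)C(OC(=O)C(F)(F)F)c2c(cc(OCOC)c(Br)c2OCOC)OC1 | intermediate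
15 | 4,7-dibromo-6,8-bis(methoxymethoxy)-3-methyl-2,5-dihydro-1-benzoxepine | CC1=C(Br)Cc2c(cc(OCOC)c(Br)c2OCOC)OC1 | intermediate
16 | 3-(3,4-dihydroxyphenyl)propanoic acid | OC(=O)CCc1ccc(O)c(O)c1 | starting material
17 | methoxymethyl 3-[3,4-bis(methoxymethoxy)phenyl]propanoate | COCOC(=O)CCc1ccc(OCOC)c(OCOC)c1 | intermediate
18 | 3-[3,4-bis(methoxymethoxy)phenyl]-N-methoxy-N-methylpropanamide | CON(C)C(=O)CCc1ccc(OCOC)c(OCOC)c1 | intermediate
19 | 4-bromo-7-lithio-6,8-bis(methoxymethoxy)-3-methyl-2,5-dihydro-1-benzoxepine (not isolated) | CC1=C(Br)Cc2c(cc(OCOC)c([Li])c2OCOC)OC1 | intermediate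
20 | lithium alkoxide of the tetrahedral adduct of 19 and 18, C4 bromide intact (not isolated) | CC1=C(Br)Cc2c(cc(OCOC)c(C(O[Li])(CCc3ccc(OCOC)c(OCOC)c3)N(C)OC)c2OCOC)OC1 | intermediate
21 | the same tetrahedral adduct lithiated at C4 (not isolated) | CC1=C([Li])Cc2c(cc(OCOC)c(C(O[Li])(CCc3ccc(OCOC)c(OCOC)c3)N(C)OC)c2OCOC)OC1 | intermediate
22 | 1-[6,8-bis(methoxymethoxy)-3-methyl-2,5-dihydro-1-benzoxepin-7-yl]-3-[3,4-bis(methoxymethoxy)phenyl]propan-1-one | CC1=CCc2c(cc(OCOC)c(C(=O)CCc3ccc(OCOC)c(OCOC)c3)c2OCOC)OC1 | intermediate
23 | 3-(3,4-dihydroxyphenyl)-1-(6,8-dihydroxy-3-methyl-2,5-dihydro-1-benzoxepin-7-yl)propan-1-one (CNP0203471.0) | CC1=CCc2c(cc(O)c(C(=O)CCc3ccc(O)c(O)c3)c2O)OC1 | target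

Total step count: 10 (eight in the main line, two for the side chain).
Longest linear sequence: 8 steps (steps 1–6, 9, 10).

Steps most likely to fail

1. Step 6 (the new method).
- **Possible failures:**
  - The cyclopropane may ionise too early, during the carbene stage.
  - Proton loss from the allyl cation may outrun hydride transfer.
  - Hydride may be delivered to C3.
  - The silver ion may oxidise the silane.
  - The C6 MOM oxygen may take part at the C5 cation, with loss of its methyl group.
- **Fallback:** it uses known chemistry only, sets out from 10 and comes back at 15.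
  - Cyclopropane 12 is made under phase-transfer conditions (CHBr3, 50% aq NaOH, BnEt3NCl, CH2Cl2) and isolated.
  - AgNO3 with CaCO3 in aqueous acetone then opens it with capture by water, the long-known solvolytic form of this ring enlargement. This gives 4,7-dibromo-6,8-bis(methoxymethoxy)-3-methyl-2,5-dihydro-1-benzoxepin-5-ol F1.
  - In a separate, silver-free flask the benzylic-allylic alcohol is deoxygenated by ionic hydrogenation (Et3SiH, CF3CO2H, CH2Cl2, −40 °C) to 15.
  - Ring opening and reduction can then be tuned apart, and water traps the cation much faster than it can lose a proton.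

2. Step 9.
- **Possible failures:**
  - The first exchange may leak to the alkenyl bromide.
  - The hindered aryllithium may enolise the amide.
  - The tetrahedral adduct may break down during the second exchange, followed by over-addition.
- **Fallback:** it sets out from 15 and 18 and comes back at 22.
  - The sequence is stopped after the acylation (n-BuLi, then 18, then aq NH4Cl). This gives 1-[4-bromo-6,8-bis(methoxymethoxy)-3-methyl-2,5-dihydro-1-benzoxepin-7-yl]-3-[3,4-bis(methoxymethoxy)phenyl]propan-1-one F2.
  - The C4 bromide of the isolated ketone is then removed by a radical chain reduction (Bu3SnH, AIBN, toluene, 80 °C) instead of a polar exchange. This route tolerates the ketone and needs no second organolithium.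

3. Step 4.
- **Possible failures:** the second deprotonation of the aggregated lithium alkoxide may be sluggish, and metalation may leak to C8.
- **Fallback:** it sets out from 6 and comes back at 22. The aryl bromide is given up, and the arene is metalated only at the end, on a neutral and soluble ether.
  - Dehydration of 6 under the conditions of step 5 gives 5,7-bis(methoxymethoxy)-3-methyl-2H-chromene F3.
  - The carbene stage of step 6 gives 1,1-dibromo-5,7-bis(methoxymethoxy)-1a-methyl-1,1a,2,7b-tetrahydrocyclopropa[c]chromene F4.
  - The silver and silane stage gives 4-bromo-6,8-bis(methoxymethoxy)-3-methyl-2,5-dihydro-1-benzoxepine F5.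
  - Treatment with t-BuLi and then MeOH at −78 °C gives 6,8-bis(methoxymethoxy)-3-methyl-2,5-dihydro-1-benzoxepine F6.
  - This ether is lithiated between its MOM groups (n-BuLi–TMEDA, Et2O, −20 °C, a weakly polar medium that favours coordination-driven ring metalation over allylic deprotonation) and acylated with 18 to give 22.

Further compounds
F1 | step 6 | 4,7-dibromo-6,8-bis(methoxymethoxy)-3-methyl-2,5-dihydro-1-benzoxepin-5-ol (racemic) | CC1=C(Br)C(O)c2c(cc(OCOC)c(Br)c2OCOC)OC1
F2 | step 9 | 1-[4-bromo-6,8-bis(methoxymethoxy)-3-methyl-2,5-dihydro-1-benzoxepin-7-yl]-3-[3,4-bis(methoxymethoxy)phenyl]propan-1-one | CC1=C(Br)Cc2c(cc(OCOC)c(C(=O)CCc3ccc(OCOC)c(OCOC)c3)c2OCOC)OC1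
F3 | step 4 | 5,7-bis(methoxymethoxy)-3-methyl-2H-chromene | CC1=Cc2c(OCOC)cc(OCOC)cc2OC1
F4 | step 4 | 1,1-dibromo-5,7-bis(methoxymethoxy)-1a-methyl-1,1a,2,7b-tetrahydrocyclopropa[c]chromene (racemic, cis-fused) | CC12COc3cc(OCOC)cc(OCOC)c3C1C2(Br)Br
F5 | step 4 | 4-bromo-6,8-bis(methoxymethoxy)-3-methyl-2,5-dihydro-1-benzoxepine | CC1=C(Br)Cc2c(cc(OCOC)cc2OCOC)OC1
F6 | step 4 | 6,8-bis(methoxymethoxy)-3-methyl-2,5-dihydro-1-benzoxepine | CC1=CCc2c(cc(OCOC)cc2OCOC)OC1
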